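Ring C (bicyclo[3.3.1]nonane numbering: ester-bearing bridgehead C1, epoxide bridge C9, bridgehead C5, C6H2, ring-fusion C7H and quaternary C8) is cut out of a cycloheptanone. The disconnection rests on the C1–C8 bond between two fully substituted carbons and on the C1 ester: a photochemical Wolff rearrangement of an α-diazo cycloheptanone lets C8 migrate with retention to the diazo carbon, contracts the seven-membered ring to ring C and turns the extruded carbonyl carbon into the methyl ester. The precursor is a 2-allyl-2-methyl-3-isopropenyl cycloheptanone with a ketal-masked second carbonyl; the derived β-keto ester takes ring D by Michael/aldol annulation, then rings B and A.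

Key step: step 8

Remark: C-1 to C-9 are the bicyclo[3.3.1]nonane positions of the ring C/ring D core (C-2 CH2, C-3 carbinol carbon, C-4 ketone); ring A is the lactone and ring B the cycloheptadiene; centres written without configuration in a SMILES are epimer mixtures that are later enolised, oxidised or made sp2.

Step 1
Reactants: 1 cycloheptane-1,3-dione
Product: 2 3-isobutoxycyclohept-2-en-1-one
Conditions: i-BuOH, PPTS (cat.), toluene, reflux, Dean–Stark
Reagents that add atoms: 2-methylpropan-1-ol, CC(C)CO
Why: Acid-catalysed enol etherification of the 1,3-dione under water removal gives the vinylogous ester, which masks one carbonyl and directs later enolate chemistry to the α′ carbon.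

Step 2
Reactants: 2 3-isobutoxycyclohept-2-en-1-one
Product: 4 3-isobutoxycyclohepta-2,6-dien-1-one, via silyl dienol ether 3 (not isolated)
Conditions: LDA, THF, −78 °C; TMSCl; then Pd(OAc)2, MeCN, rt
Reagents that add atoms: chlorotrimethylsilane, C[Si](C)(C)Cl (silicon retained only in 3)
Why: Kinetic α′-deprotonation and O-silylation give the 2-silyloxy diene, which palladium diacetate dehydrogenates to the cross-conjugated dienone (Saegusa–Ito oxidation), β-hydride elimination being possible only toward the ring CH2.

Step 3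
Reactants: 4 3-isobutoxycyclohepta-2,6-dien-1-one
Product: 5 (R)-3-isobutoxy-6-(prop-1-en-2-yl)cyclohept-2-en-1-one
Conditions: isopropenyl-B(pin), [Rh(cod)Cl]2 (cat.), (R)-BINAP, K3PO4, dioxane/H2O, 40 °C
Reagents that add atoms: isopropenylboronic acid pinacol ester, CC(=C)B1OC(C)(C)C(C)(C)O1
Why: Rhodium-catalysed asymmetric 1,4-addition of the alkenylboronate (Hayashi–Miyaura reaction) should occur at the unsubstituted enone β-carbon and not at the alkoxy-bearing one, and the (R)-BINAP ligand sets the future C-7 centre by face-selective carborhodation in the sense known for cyclohept-2-enone.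

Step 4
Reactants: 5 (R)-3-isobutoxy-6-(prop-1-en-2-yl)cyclohept-2-en-1-one
Product: 6 (6R)-3-isobutoxy-7-methyl-6-(prop-1-en-2-yl)cyclohept-2-en-1-one (C-7 epimers)
Conditions: LDA, THF, −78 °C; MeI, −78 → 0 °C
Reagents that add atoms: iodomethane, CI
Why: Kinetic α′-enolate alkylation of the vinylogous ester places the methyl group next to the carbonyl, and the configuration of this carbon does not matter because it is enolised again in step 5.

Step 5
Reactants: 6 (6R)-3-isobutoxy-7-methyl-6-(prop-1-en-2-yl)cyclohept-2-en-1-one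
Product: 7 (6S,7S)-7-allyl-3-isobutoxy-7-methyl-6-(prop-1-en-2-yl)cyclohept-2-en-1-one
Conditions: LDA, THF, −78 °C; allyl bromide, DMPU, −78 °C → rt
Reagents that add atoms: allyl bromide, C=CCBr
Why: A second α′-enolate alkylation creates the quaternary centre (future C-8), allyl bromide approaching the enolate anti to the neighbouring isopropenyl group so that allyl and isopropenyl end trans (1,2-induction).

Step 6
Reactants: 7 (6S,7S)-7-allyl-3-isobutoxy-7-methyl-6-(prop-1-en-2-yl)cyclohept-2-en-1-one
Product: 8 (4S,5S)-4-allyl-4-methyl-5-(prop-1-en-2-yl)cycloheptane-1,3-dione 1-(2,2-dimethylpropane-1,3-diyl) ketal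
Conditions: 2,2-dimethylpropane-1,3-diol, TsOH·H2O (cat.), benzene, reflux (isobutanol distilled off)
Reagents that add atoms: 2,2-dimethylpropane-1,3-diol, OCC(C)(C)CO
Why: Acid-catalysed exchange of the enol ether with the 1,3-diol (transketalisation) should place the cyclic ketal on the unhindered carbonyl carbon and leave the ketone next to the quaternary carbon free, driven by removal of isobutanol.

Step 7
Reactants: 8 (4S,5S)-4-allyl-4-methyl-5-(prop-1-en-2-yl)cycloheptane-1,3-dione 1-(2,2-dimethylpropane-1,3-diyl) ketal
Product: 10 2-diazo derivative of 8 (α-diazo ketone), via trifluoroacetyl ketone 9 (not isolated)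
Conditions: LiHMDS, THF, −78 °C; CF3CO2CH2CF3; then MsN3, Et3N, H2O, MeCN, rt
Reagents that add atoms: methanesulfonyl azide, CS(=O)(=O)N=[N+]=[N-]; 2,2,2-trifluoroethyl trifluoroacetate, FC(F)(F)COC(=O)C(F)(F)F (retained only in 9)
Why: Detrifluoroacetylative diazo transfer of the Regitz type, in which the only enolisable α-carbon is trifluoroacetylated and the activated dicarbonyl then accepts the diazo group from the sulfonyl azide with loss of the trifluoroacetyl group.

Step 8
Reactants: 10 2-diazo derivative of 8 (α-diazo ketone)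
Product: 13 methyl (2S,3S)-2-allyl-2-methyl-6-oxo-3-(prop-1-en-2-yl)cyclohexane-1-carboxylate (C-1 epimers), via ketene 11 (not isolated), via ketal ester 12 (not isolated)
Conditions: hν (300 nm), MeOH, rt; then 1 M aq. HCl, THF, rt
Reagents that add atoms: methanol, CO; water, O
Why: Photoexcitation of the α-diazo ketone expels N2 while the C-8–C(=O) bond, the only migratable bond on the single flanking carbonyl, shifts to the diazo carbon (Wolff rearrangement), so the carbonyl carbon leaves the ring as a ketene that methanol traps as the methyl ester; acid then unmasks the ring ketone. The closest known reaction type is the photochemical Wolff ring contraction of cyclic 2-diazo ketones to ring-contracted esters. No ring is closed by cyclisation: ring C (C-1, C-8, C-7, C-6, C-5, C-9) arises from the seven-membered ring by excision of one carbon, which forges the hindered C-1–C-8 bond intramolecularly. C-8 migrates with retention and C-7 is untouched, so both centres set in steps 3 and 5 are carried over, whereas C-1 is formed as an epimer mixture that is enolised in steps 9 and 10. The step needs one migrating group and no carbene side reactions: the second carbonyl is a ketal, so only C-8 can migrate and the neighbouring ketal carbon offers no hydrogen for a 1,2-shift, and the isolated alkenes do not absorb at 300 nm.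

Step 9
Reactants: 13 methyl (2S,3S)-2-allyl-2-methyl-6-oxo-3-(prop-1-en-2-yl)cyclohexane-1-carboxylate
Product: 14 methyl (2S,3S)-2-allyl-2,5-dimethyl-6-oxo-3-(prop-1-en-2-yl)cyclohexane-1-carboxylate (C-1 and C-5 epimers)
Conditions: NaH, THF, 0 °C; n-BuLi, −20 °C; MeI, −78 → 0 °C
Reagents that add atoms: iodomethane, CI
Why: γ-Alkylation of the β-keto ester dianion, whose second and more reactive carbanion at the ketone α′-carbon (future C-5) is methylated selectively.

Step 10
Reactants: 14 methyl (2S,3S)-2-allyl-2,5-dimethyl-6-oxo-3-(prop-1-en-2-yl)cyclohexane-1-carboxylate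
Product: 16 ketol methyl 8-allyl-4-hydroxy-3,5,8-trimethyl-9-oxo-7-(prop-1-en-2-yl)bicyclo[3.3.1]nonane-1-carboxylate (ring D bridge anti to the C-8 methyl; C-3/C-4 epimers), via Michael adduct 15 (not isolated)
Conditions: methacrolein, 1,1,3,3-tetramethylguanidine, CH2Cl2, −20 °C → rt
Reagents that add atoms: methacrolein, CC(=C)C=O
Why: Base-catalysed Michael addition of the β-keto ester to methacrolein followed by intramolecular aldol addition of the ketone α′-carbon (Michael/aldol α,α′-annulation) should close ring D, the acceptor adding to C-1 anti to the pseudo-axial C-8 methyl (axial attack on the half-chair enolate) and the aldol being able to close only cis, which fixes C-1 and C-5.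

Step 11
Reactants: 16 ketol methyl 8-allyl-4-hydroxy-3,5,8-trimethyl-9-oxo-7-(prop-1-en-2-yl)bicyclo[3.3.1]nonane-1-carboxylate
Product: 17 methyl 8-allyl-4-hydroxy-3,5,8-trimethyl-9-methylene-7-(prop-1-en-2-yl)bicyclo[3.3.1]nonane-1-carboxylate
Conditions: Cp2Ti(μ-CH2)(μ-Cl)AlMe2 (Tebbe reagent, 2.5 equiv), pyridine, THF, −40 → 0 °C
Reagents that add atoms: Tebbe reagent Cp2Ti(μ-CH2)(μ-Cl)AlMe2, C[Al](C)C[Ti](Cl)(C1C=CC=C1)C1C=CC=C1 (drawn open-chain)
Why: Tebbe methylenation should convert the non-enolisable bridge ketone into the exocyclic methylene by cycloaddition and cycloreversion with the titanium methylidene, which attacks ketones faster than the hindered ester, while the free hydroxyl is only titanated and returns on work-up.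

Step 12
Reactants: 17 methyl 8-allyl-4-hydroxy-3,5,8-trimethyl-9-methylene-7-(prop-1-en-2-yl)bicyclo[3.3.1]nonane-1-carboxylate
Product: 18 methyl 8-allyl-3,5,8-trimethyl-9-methylene-4-oxo-7-(prop-1-en-2-yl)bicyclo[3.3.1]nonane-1-carboxylate (C-3 epimers)
Conditions: Dess–Martin periodinane, NaHCO3, CH2Cl2, rt
Reagents that add atoms: none
Why: Dess–Martin oxidation of the hindered secondary alcohol gives the ring D ketone, which cannot conjugate with the methylene because C-5 carries no hydrogen.

Step 13
Reactants: 18 methyl 8-allyl-3,5,8-trimethyl-9-methylene-4-oxo-7-(prop-1-en-2-yl)bicyclo[3.3.1]nonane-1-carboxylate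
Product: 21 methyl 8-allyl-3,5,8-trimethyl-9-methylene-7-(2-methyloxiran-2-yl)-4-oxo-3-(triethylsilyloxy)bicyclo[3.3.1]nonane-1-carboxylate (silyloxy group on the C-9 side; oxirane epimers), via silyl enol ether 19 (not isolated), via silyloxy ketone 20 (not isolated)
Conditions: KHMDS, TESCl, THF, −78 °C; then mCPBA (2.2 equiv), NaHCO3, CH2Cl2, −20 → 0 °C
Reagents that add atoms: chlorotriethylsilane, CC[Si](Cl)(CC)CC; 3-chloroperbenzoic acid, OOC(=O)c1cccc(Cl)c1
Why: Regiospecific enolisation (only C-3 carries an α-hydrogen) and O-silylation give the enol ether, whose Rubottom oxidation from the exposed face turned away from ring C installs the C-3 oxygen with silyl migration, while the second equivalent of peracid epoxidises the 1,1-disubstituted isopropenyl group faster than the monosubstituted allyl group and the shielded bridge methylene (Prilezhaev epoxidation).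

Step 14
Reactants: 21 methyl 8-allyl-3,5,8-trimethyl-9-methylene-7-(2-methyloxiran-2-yl)-4-oxo-3-(triethylsilyloxy)bicyclo[3.3.1]nonane-1-carboxylate
Product: 22 methyl 8-allyl-3,5,8-trimethyl-9-methylene-4-oxo-7-(1-oxopropan-2-yl)-3-(triethylsilyloxy)bicyclo[3.3.1]nonane-1-carboxylate (side-chain epimers)
Conditions: BF3·OEt2, CH2Cl2, −78 °C
Reagents that add atoms: none
Why: Lewis-acid-promoted Meinwald rearrangement, in which the 2,2-disubstituted epoxide opens at the tertiary carbon and a 1,2-hydride shift gives the α-methyl aldehyde whose new methine is made sp2 again in step 19.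

Step 15
Reactants: 23 vinyl bromide
Product: 26 (3-bromo-2-methylbut-3-en-2-yl)oxy(triethyl)silane, via 1-bromovinyllithium 24 (not isolated), via lithium alkoxide 25 (not isolated)
Conditions: LDA, THF/Et2O/pentane, −110 °C; acetone; then TESOTf, −78 °C → rt
Reagents that add atoms: acetone, CC(C)=O; triethylsilyl trifluoromethanesulfonate, CC[Si](CC)(CC)OS(=O)(=O)C(F)(F)F; lithium diisopropylamide, [Li]N(C(C)C)C(C)C (lithium retained only in 24 and 25)
Why: Deprotonation of vinyl bromide gives 1-bromovinyllithium, which undergoes 1,2-addition to acetone, and the tertiary alkoxide is O-silylated in the same flask.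

Step 16
Reactants: 22 methyl 8-allyl-3,5,8-trimethyl-9-methylene-4-oxo-7-(1-oxopropan-2-yl)-3-(triethylsilyloxy)bicyclo[3.3.1]nonane-1-carboxylate; 26 (3-bromo-2-methylbut-3-en-2-yl)oxy(triethyl)silane
Product: 28 allylic alcohol methyl 8-allyl-7-[3-hydroxy-5-methyl-4-methylene-5-(triethylsilyloxy)hexan-2-yl]-3,5,8-trimethyl-9-methylene-4-oxo-3-(triethylsilyloxy)bicyclo[3.3.1]nonane-1-carboxylate (side-chain epimers), via alkenyllithium 27 (not isolated)
Conditions: 26, t-BuLi, Et2O, −78 °C; then 22, THF, −78 °C
Reagents that add atoms: tert-butyllithium, [Li]C(C)(C)C (lithium retained only in 27)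
Why: Bromine–lithium exchange gives the alkenyllithium, whose 1,2-addition to the aldehyde should be far faster at −78 °C than attack on the fully α-substituted ketone or the neopentyl ester.

Step 17
Reactants: 28 allylic alcohol (as named in step 16)
Product: 29 enone methyl 8-allyl-3,5,8-trimethyl-9-methylene-7-[5-methyl-4-methylene-3-oxo-5-(triethylsilyloxy)hexan-2-yl]-4-oxo-3-(triethylsilyloxy)bicyclo[3.3.1]nonane-1-carboxylate
Conditions: Dess–Martin periodinane, NaHCO3, CH2Cl2, 0 °C → rt
Reagents that add atoms: none
Why: Dess–Martin oxidation of the allylic alcohol gives the α-methylene ketone needed for ring closure.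

Step 18
Reactants: 29 enone (as named in step 17)
Product: 30 ring B cycloheptenone in which C-7 and C-8 are bridged by CH(CH3)–C(=O)–C[C(CH3)2OSiEt3]=CH–CH2 (trans ring fusion)
Conditions: second-generation Hoveyda–Grubbs catalyst (cat.), toluene, 80 °C
Reagents that add atoms: none
Why: Ring-closing metathesis between the allyl group and the 1,1-disubstituted enone alkene should form the seven-membered ring B with its trisubstituted alkene and release ethene, the bridge methylene between two quaternary carbons being too hindered to engage the ruthenium carbene.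

Step 19
Reactants: 30 ring B cycloheptenone
Product: 31 dienyl triflate with the ring B unit C(CH3)=C(OTf)–C[C(CH3)2OSiEt3]=CH–CH2
Conditions: KHMDS, THF, −78 °C; PhNTf2, −78 → 0 °C
Reagents that add atoms: N-phenylbis(trifluoromethanesulfonimide), FC(F)(F)S(=O)(=O)N(c1ccccc1)S(=O)(=O)C(F)(F)F
Why: Kinetic α′-deprotonation of the cycloheptenone (the ring D ketone has no α-hydrogen) and O-triflation of the cross-conjugated dienolate give the 2-triflyloxy-1,3-diene, which fixes the position of both ring B double bonds.

Step 20
Reactants: 31 dienyl triflate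
Product: 32 diene diester with CH2CO2CH3 at the former triflate carbon
Conditions: BrZnCH2CO2Me, Pd2(dba)3 (cat.), XPhos, THF, 60 °C
Reagents that add atoms: (2-methoxy-2-oxoethyl)zinc bromide, COC(=O)C[Zn]Br
Why: Palladium-catalysed Negishi coupling of the dienyl triflate with the Reformatsky zinc enolate attaches the acetate unit at the triflate carbon without moving the diene.

Step 21
Reactants: 32 diene diester
Product: 34 lactone alcohol (the 9-methylene analogue of the target), via diol ester 33 (not isolated)
Conditions: TBAF, THF, 0 °C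
Reagents that add atoms: none
Why: Fluoride cleaves both triethylsilyl ethers and the tertiary allylic alkoxide closes the six-membered lactone (ring A) by intramolecular transesterification, helped by the gem-dimethyl group.

Step 22
Reactants: 34 lactone alcohol
Product: 35 target CNP0605450.1
Conditions: VO(acac)2 (cat.), t-BuOOH, CH2Cl2, 0 °C → rt
Reagents that add atoms: tert-butyl hydroperoxide, CC(C)(C)OO
Why: Vanadium-catalysed hydroxyl-directed epoxidation, in which the tertiary C-3 hydroxyl lying on the ring D face of the bridge methylene binds the vanadium peroxide and delivers oxygen to that face, should give the spiro-epoxide with the required configuration and leave the undirected diene untouched.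

Compound list
1 | cycloheptane-1,3-dione | O=C1CCCCC(=O)C1 | starting material
2 | 3-isobutoxycyclohept-2-en-1-one | O=C1C=C(OCC(C)C)CCCC1 | intermediate
3 | 1-isobutoxy-3-(trimethylsilyloxy)cyclohepta-1,3-diene (formed in situ) | C[Si](C)(C)OC1=CCCCC(OCC(C)C)=C1 | intermediate
4 | 3-isobutoxycyclohepta-2,6-dien-1-one | O=C1C=CCCC(OCC(C)C)=C1 | intermediate
5 | (R)-3-isobutoxy-6-(prop-1-en-2-yl)cyclohept-2-en-1-one | O=C1C[C@H](C(C)=C)CCC(OCC(C)C)=C1 | intermediate
6 | (6R)-3-isobutoxy-7-methyl-6-(prop-1-en-2-yl)cyclohept-2-en-1-one, C-7 epimers | O=C1C(C)[C@H](C(C)=C)CCC(OCC(C)C)=C1 | intermediate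
7 | (6S,7S)-7-allyl-3-isobutoxy-7-methyl-6-(prop-1-en-2-yl)cyclohept-2-en-1-one (allyl trans to isopropenyl) | O=C1[C@@](C)(CC=C)[C@H](C(C)=C)CCC(OCC(C)C)=C1 | intermediate
8 | (4S,5S)-4-allyl-4-methyl-5-(prop-1-en-2-yl)cycloheptane-1,3-dione 1-(2,2-dimethylpropane-1,3-diyl) ketal | O=C1CC2(OCC(C)(C)CO2)CC[C@@H](C(C)=C)[C@]1(C)CC=C | intermediate
9 | 2-trifluoroacetyl derivative of 8 (formed in situ) | O=C1C(C(=O)C(F)(F)F)C2(OCC(C)(C)CO2)CC[C@@H](C(C)=C)[C@]1(C)CC=C | intermediate
10 | 2-diazo derivative of 8 (α-diazo ketone) | O=C1C(=[N+]=[N-])C2(OCC(C)(C)CO2)CC[C@@H](C(C)=C)[C@]1(C)CC=C | intermediate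
11 | ring-contracted ketene (formed in situ) | O=C=C1C2(OCC(C)(C)CO2)CC[C@@H](C(C)=C)[C@]1(C)CC=C | intermediate
12 | ketal of 13 (formed in situ), C-1 epimers | COC(=O)C1C2(OCC(C)(C)CO2)CC[C@@H](C(C)=C)[C@]1(C)CC=C | intermediate
13 | methyl (2S,3S)-2-allyl-2-methyl-6-oxo-3-(prop-1-en-2-yl)cyclohexane-1-carboxylate, C-1 epimers | COC(=O)C1C(=O)CC[C@@H](C(C)=C)[C@]1(C)CC=C | intermediate
14 | methyl (2S,3S)-2-allyl-2,5-dimethyl-6-oxo-3-(prop-1-en-2-yl)cyclohexane-1-carboxylate, C-1 and C-5 epimers | COC(=O)C1C(=O)C(C)C[C@@H](C(C)=C)[C@]1(C)CC=C | intermediate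
15 | Michael adduct, 1-(2-methyl-3-oxopropyl) derivative of 14 (formed in situ) | COC(=O)[C@@]1(CC(C)C=O)C(=O)C(C)C[C@@H](C(C)=C)[C@]1(C)CC=C | intermediate
16 | methyl 8-allyl-4-hydroxy-3,5,8-trimethyl-9-oxo-7-(prop-1-en-2-yl)bicyclo[3.3.1]nonane-1-carboxylate; ring D bridge anti to the C-8 methyl and syn to C-7 H; C-3/C-4 epimers | COC(=O)[C@]12CC(C)C(O)[C@](C)(C[C@@H](C(C)=C)[C@]1(C)CC=C)C2=O | intermediate
17 | 9-methylene analogue of 16 | COC(=O)[C@]12CC(C)C(O)[C@](C)(C[C@@H](C(C)=C)[C@]1(C)CC=C)C2=C | intermediate
18 | 4-ketone of 17, C-3 epimers | COC(=O)[C@]12CC(C)C(=O)[C@](C)(C[C@@H](C(C)=C)[C@]1(C)CC=C)C2=C | intermediate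
19 | triethylsilyl enol ether of 18 (formed in situ) | COC(=O)[C@]12CC(C)=C(O[Si](CC)(CC)CC)[C@](C)(C[C@@H](C(C)=C)[C@]1(C)CC=C)C2=C | intermediate
20 | 3-(triethylsilyloxy) ketone, silyloxy group on the C-9 side (formed in situ) | COC(=O)[C@]12C[C@@](C)(O[Si](CC)(CC)CC)C(=O)[C@](C)(C[C@@H](C(C)=C)[C@]1(C)CC=C)C2=C | intermediate
21 | 7-(2-methyloxiran-2-yl) analogue of 20, oxirane epimers | COC(=O)[C@]12C[C@@](C)(O[Si](CC)(CC)CC)C(=O)[C@](C)(C[C@@H](C3(C)CO3)[C@]1(C)CC=C)C2=C | intermediate
22 | 7-(1-oxopropan-2-yl) aldehyde, side-chain epimers | COC(=O)[C@]12C[C@@](C)(O[Si](CC)(CC)CC)C(=O)[C@](C)(C[C@@H](C(C)C=O)[C@]1(C)CC=C)C2=C | intermediate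
23 | vinyl bromide | C=CBr | starting material
24 | 1-bromovinyllithium (formed in situ) | [Li]C(Br)=C | intermediate
25 | lithium 3-bromo-2-methylbut-3-en-2-olate (formed in situ) | [Li+].[O-]C(C)(C)C(Br)=C | intermediate
26 | (3-bromo-2-methylbut-3-en-2-yl)oxy(triethyl)silane | C=C(Br)C(C)(C)O[Si](CC)(CC)CC | intermediate
27 | alkenyllithium from 26 (formed in situ) | [Li]C(=C)C(C)(C)O[Si](CC)(CC)CC | intermediate
28 | allylic alcohol from 22 and 27, side-chain epimers | COC(=O)[C@]12C[C@@](C)(O[Si](CC)(CC)CC)C(=O)[C@](C)(C[C@@H](C(C)C(O)C(=C)C(C)(C)O[Si](CC)(CC)CC)[C@]1(C)CC=C)C2=C | intermediate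
29 | α-methylene ketone from 28 | COC(=O)[C@]12C[C@@](C)(O[Si](CC)(CC)CC)C(=O)[C@](C)(C[C@@H](C(C)C(=O)C(=C)C(C)(C)O[Si](CC)(CC)CC)[C@]1(C)CC=C)C2=C | intermediate
30 | ring B cycloheptenone, trans ring fusion | COC(=O)[C@]12C[C@@](C)(O[Si](CC)(CC)CC)C(=O)[C@](C)(C[C@H]3C(C)C(=O)C(C(C)(C)O[Si](CC)(CC)CC)=CC[C@@]31C)C2=C | intermediate
31 | dienyl triflate of 30 | COC(=O)[C@]12C[C@@](C)(O[Si](CC)(CC)CC)C(=O)[C@](C)(C[C@H]3C(C)=C(OS(=O)(=O)C(F)(F)F)C(C(C)(C)O[Si](CC)(CC)CC)=CC[C@@]31C)C2=C | intermediate
32 | diene diester (CH2CO2CH3 in place of the triflate) | COC(=O)[C@]12C[C@@](C)(O[Si](CC)(CC)CC)C(=O)[C@](C)(C[C@H]3C(C)=C(CC(=O)OC)C(C(C)(C)O[Si](CC)(CC)CC)=CC[C@@]31C)C2=C | intermediate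
33 | diol ester (formed in situ) | COC(=O)[C@]12C[C@@](C)(O)C(=O)[C@](C)(C[C@H]3C(C)=C(CC(=O)OC)C(C(C)(C)O)=CC[C@@]31C)C2=C | intermediate
34 | lactone alcohol, 9-methylene analogue of the target | COC(=O)[C@]12C[C@@](C)(O)C(=O)[C@](C)(C[C@H]3C(C)=C4CC(=O)OC(C)(C)C4=CC[C@@]31C)C2=C | intermediate
35 | CNP0605450.1 | COC(=O)[C@]12C[C@@](C)(O)C(=O)[C@](C)(C[C@H]3C(C)=C4CC(=O)OC(C)(C)C4=CC[C@@]31C)[C@]21CO1 | target

Total step count: 22 (21 in the main line and 1 for reagent 26). Longest linear sequence: 21 steps (steps 1 to 14 and 16 to 22).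

Steps most likely to fail

Step 10. The Michael addition has to join the tertiary β-keto ester carbon, which sits next to the quaternary C-8, to methacrolein. Slow addition, retro-Michael cleavage of the adduct and base-induced polymerisation of the enal may leave the annulation incomplete. The fallback sets out from 14 and comes back at 19. The dianion of 14 (NaH, then n-BuLi) would be added 1,2 to methacrolein at the ketone α′-carbon to give the γ-aldol adduct F1. Dess–Martin oxidation would give the isopropenyl ketone F2. Intramolecular 6-endo Michael addition of the β-keto ester (Cs2CO3, MeCN) would then close ring D to the bicyclic diketone F3, so that the bond to the congested C-1 is formed intramolecularly. The face of attack at C-5 in the aldol step is not secured, and the bicycle with ring D anti to the C-8 methyl would have to be separated from its isomer here. KHMDS and TESCl would convert the only enolisable ketone into the silyl enol ether F4, and Tebbe methylenation of the remaining bridge ketone would give 19, which enters step 13 at the peracid stage.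

Step 11. The bridge ketone lies between two quaternary carbons. The titanium methylidene may react sluggishly, may attack the ester carbonyl instead, or the Lewis-acidic reagent may trigger retro-aldol cleavage of the β-hydroxy ketone. The fallback sets out from 16 and comes back at 17 by a Peterson olefination: (trimethylsilyl)methyllithium with anhydrous CeCl3 (excess, THF, −78 °C) should add to the ketone to give the β-hydroxysilane F5, and KH in THF should then eliminate trimethylsilanolate to give 17.

Step 20. Oxidative addition and transmetalation at a triflate flanked by a tetrasubstituted alkene carbon and by the carbon bearing the silyloxy-isopropyl group may be slow, so that reduction of the triflate or its hydrolysis back to the ketone competes. The fallback sets out from 30 and comes back at 32. 1,2-Addition of the lithium enolate of methyl acetate (LDA, MeOAc, THF, −78 °C) to the ring B ketone would give the tertiary allylic alcohol F6. Dehydration with Burgess reagent (benzene, 50 °C) would remove the hydroxyl together with the ring methine hydrogen to give 32; the isomer dehydrated toward the ester CH2 would have to be separated.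

Further compounds
F1 | step 10 | γ-aldol adduct of 14 with methacrolein, epimers | COC(=O)C1C(=O)C(C)(C(O)C(C)=C)C[C@@H](C(C)=C)[C@]1(C)CC=C
F2 | step 10 | isopropenyl ketone from F1, epimers | COC(=O)C1C(=O)C(C)(C(=O)C(C)=C)C[C@@H](C(C)=C)[C@]1(C)CC=C
F3 | step 10 | bicyclic 4,9-diketone (4-oxo analogue of 16), C-3 epimers | COC(=O)[C@]12CC(C)C(=O)[C@](C)(C[C@@H](C(C)=C)[C@]1(C)CC=C)C2=O
F4 | step 10 | triethylsilyl enol ether of F3 | COC(=O)[C@]12CC(C)=C(O[Si](CC)(CC)CC)[C@](C)(C[C@@H](C(C)=C)[C@]1(C)CC=C)C2=O
F5 | step 11 | 9-hydroxy-9-(trimethylsilylmethyl) adduct of 16, epimers | COC(=O)[C@]12CC(C)C(O)[C@](C)(C[C@@H](C(C)=C)[C@]1(C)CC=C)C2(O)C[Si](C)(C)C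
F6 | step 20 | tertiary allylic alcohol from 30 and methyl acetate enolate, epimers | COC(=O)[C@]12C[C@@](C)(O[Si](CC)(CC)CC)C(=O)[C@](C)(C[C@H]3C(C)C(O)(CC(=O)OC)C(C(C)(C)O[Si](CC)(CC)CC)=CC[C@@]31C)C2=C
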